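## Retrosynthetic overview
1. The acetate comes from the free (S)-carbinol, which is carried as its TBDPS ether. The 2-methoxy-4-pyrone comes from O-methylation of the tautomeric 4-hydroxy-2-pyrone at its lactone carbonyl oxygen.
2. The pyrone is the only ring. It is closed late, in one event, by lactonisation of an acyclic methyl 2,4-diethyl-3,5-dioxoalkanoate.
3. The key C–C disconnection is the future pyrone C5–C6 bond. It is made by an intermolecular aldol of the γ-carbon of the methyl 2-ethyl-3-oxohexanoate dianion with (11S)-11-silyloxydodecanal, followed by oxidation of the carbinol.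
4. The aldehyde comes from ozonolysis of silylated (S)-tridec-12-en-2-ol. That alcohol comes from dec-9-enyl Grignard (from dec-9-en-1-ol) plus (S)-propylene oxide, the sole source of chirality.
5. The keto ester comes from methyl 3-oxohexanoate plus iodoethane.

Assumption: small group-transfer reagents (CBr4, TBDPSCl, O3, EtI, MeOTf, Ac2O) are treated as reagents and given by SMILES at their step, not numbered.

## Route

Step 1
Reactants: 1 dec-9-en-1-ol
Product: 2 10-bromodec-1-ene
Conditions: CBr4 (1.2 equiv), PPh3 (1.25 equiv), CH2Cl2, 0 °C to rt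
Reagents that add atoms: carbon tetrabromide, BrC(Br)(Br)Br
Why: Appel reaction, in which the primary alcohol is activated as its oxyphosphonium salt and displaced by bromide in an SN2 step under neutral conditions that do not touch the terminal alkene.

Step 2
Reactants: 2 10-bromodec-1-ene; 3 (S)-propylene oxide [(2S)-2-methyloxirane]
Product: 5 (2S)-tridec-12-en-2-ol, via dec-9-enylmagnesium bromide 4 (not isolated)
Conditions: Mg, I2 (cat.), THF, 25–45 °C; then CuI (10 mol %), 3, −30 to 0 °C; aq NH4Cl
Reagents that add atoms: none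
Why: Copper-catalysed Grignard opening of a terminal epoxide is an SN2 attack at the unsubstituted CH2 carbon, so no bond at the stereocentre is broken and the (S) configuration bought with 3 appears unchanged as the (2S)-carbinol of 5.

Step 3
Reactants: 5 (2S)-tridec-12-en-2-ol
Product: 6 tert-butyl(diphenyl)[(2S)-tridec-12-en-2-yloxy]silane
Conditions: TBDPSCl (1.2 equiv), imidazole (2.5 equiv), DMF, rt
Reagents that add atoms: tert-butyl(chloro)diphenylsilane (TBDPSCl), CC(C)(C)[Si](Cl)(c1ccccc1)c1ccccc1
Why: Imidazole-promoted silylation of an unhindered secondary alcohol proceeds with retention at carbon, and the TBDPS ether is chosen because it survives ozone, the dianion, Dess–Martin periodinane, DBU and the strongly acidic pyrylium triflate stage of step 9.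

Step 4
Reactants: 6 tert-butyl(diphenyl)[(2S)-tridec-12-en-2-yloxy]silane
Product: 8 (11S)-11-[(tert-butyldiphenylsilyl)oxy]dodecanal, via secondary ozonide 7 (not isolated)
Conditions: O3, CH2Cl2, −78 °C; then PPh3 (1.2 equiv), −78 °C to rt
Reagents that add atoms: ozone, [O-][O+]=O
Why: Ozonolysis (Criegee mechanism) with reductive PPh3 work-up cleaves the only C=C bond, removes the terminal CH2 as formaldehyde and so delivers exactly the C12 aldehyde without over-oxidation, while silyl ether and stereocentre are inert.

Step 5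
Reactants: 9 methyl 3-oxohexanoate
Product: 10 methyl 2-ethyl-3-oxohexanoate (racemic)
Conditions: EtI (1.2 equiv), K2CO3 (1.5 equiv), acetone, reflux
Reagents that add atoms: iodoethane, CCI
Why: Acetoacetic-ester-type C-alkylation of the soft β-keto ester enolate with a primary iodide gives the mono-ethylated product, whose new C2 centre is racemic and irrelevant because it becomes sp2 in the pyrone.

Step 6 (key step)
Reactants: 10 methyl 2-ethyl-3-oxohexanoate; 8 (11S)-11-[(tert-butyldiphenylsilyl)oxy]dodecanal
Product: 12 methyl (15S)-15-[(tert-butyldiphenylsilyl)oxy]-2,4-diethyl-5-hydroxy-3-oxohexadecanoate (mixture of C2/C4/C5 diastereomers), via dilithium dienediolate 11 (not isolated)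
Conditions: 10 (1.5 equiv), LiN(iPr)2 (LDA, commercial 2.0 M solution, 3.2 equiv), THF, −78 to 0 °C; then 8 (1.0 equiv), −78 °C; AcOH quench at −78 °C
Reagents that add atoms: none
Why: Intermolecular aldol addition of a Huckin–Weiler β-keto ester dianion, which reacts only at its more basic γ-carbon (C4) and adds to the aldehyde faster than it enolises it at −78 °C, while the cold acidic quench blocks retro-aldol and lactonisation; the new centres C2, C4 and C5 form as a mixture that is erased in steps 7 and 8, and C15 is untouched.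

Step 7
Reactants: 12 methyl (15S)-15-[(tert-butyldiphenylsilyl)oxy]-2,4-diethyl-5-hydroxy-3-oxohexadecanoate
Product: 13 methyl (15S)-15-[(tert-butyldiphenylsilyl)oxy]-2,4-diethyl-3,5-dioxohexadecanoate (keto/enol and C2/C4 mixture)
Conditions: Dess–Martin periodinane (1.5 equiv), CH2Cl2, 0 °C to rt
Reagents that add atoms: none
Why: Dess–Martin oxidation converts the β-hydroxy ketone into the 1,3-diketone at room temperature under nearly neutral conditions that avoid retro-aldol cleavage and leave ester, silyl ether and the remote stereocentre alone.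

Step 8
Reactants: 13 methyl (15S)-15-[(tert-butyldiphenylsilyl)oxy]-2,4-diethyl-3,5-dioxohexadecanoate
Product: 14 6-[(10S)-10-[(tert-butyldiphenylsilyl)oxy]undecyl]-3,5-diethyl-4-hydroxy-2H-pyran-2-one
Conditions: DBU (2 equiv), toluene, 80 °C; then 1 M HCl
Reagents that add atoms: none
Why: Base-mediated lactonisation (intramolecular O-acylation), in which the C5 enolate oxygen attacks the methyl ester in a 6-exo-trig closure, methanol is expelled and tautomerisation to the aromatic, acidic 4-hydroxy-2-pyrone makes the step irreversible.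

Step 9
Reactants: 14 6-[(10S)-10-[(tert-butyldiphenylsilyl)oxy]undecyl]-3,5-diethyl-4-hydroxy-2H-pyran-2-one
Product: 16 2-[(10S)-10-[(tert-butyldiphenylsilyl)oxy]undecyl]-3,5-diethyl-6-methoxy-4H-pyran-4-one, via 4-hydroxy-2-methoxypyrylium triflate 15 (not isolated)
Conditions: MeOTf (2 equiv), CH2Cl2, 0 °C to rt; then sat. aq NaHCO3
Reagents that add atoms: methyl trifluoromethanesulfonate (MeOTf), COS(=O)(=O)C(F)(F)F
Why: Regioselective O-methylation of the neutral hydroxypyrone with a hard methylating agent takes place at the most nucleophilic lone pair, that of the lactone carbonyl oxygen, to give the aromatic pyrylium salt 15, which loses its 4-OH proton on basic work-up to leave the 2-methoxy-4-pyrone rather than the 4-methoxy-2-pyrone formed under anionic conditions.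

Step 10
Reactants: 16 2-[(10S)-10-[(tert-butyldiphenylsilyl)oxy]undecyl]-3,5-diethyl-6-methoxy-4H-pyran-4-one
Product: 17 3,5-diethyl-2-[(10S)-10-hydroxyundecyl]-6-methoxy-4H-pyran-4-one
Conditions: Bu4NF (TBAF, 3 equiv), AcOH (3 equiv), THF, rt to 45 °C
Reagents that add atoms: none
Why: Fluoride-induced desilylation driven by the strong Si–F bond cleaves only the Si–O bond, so configuration is retained, and the acetic acid buffer keeps the medium non-basic so that the methoxypyrone is not attacked.

Step 11
Reactants: 17 3,5-diethyl-2-[(10S)-10-hydroxyundecyl]-6-methoxy-4H-pyran-4-one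
Product: 18 (2S)-11-(3,5-diethyl-6-methoxy-4-oxo-4H-pyran-2-yl)undecan-2-yl acetate (target)
Conditions: Ac2O (3 equiv), pyridine, 4-(dimethylamino)pyridine (5 mol %), CH2Cl2, rt
Reagents that add atoms: acetic anhydride, CC(=O)OC(C)=O
Why: 4-(Dimethylamino)pyridine-catalysed acylation (nucleophilic catalysis via the N-acetylpyridinium ion) esterifies the only hydroxyl group at oxygen, so the (S) centre is retained and the product is the target.

## Compound list
1 | dec-9-en-1-ol | C=CCCCCCCCCO | starting material
2 | 10-bromodec-1-ene | C=CCCCCCCCCBr | intermediate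
3 | (S)-propylene oxide, (2S)-2-methyloxirane | C[C@H]1CO1 | starting material
4 | dec-9-enylmagnesium bromide | C=CCCCCCCCC[Mg]Br | intermediate
5 | (2S)-tridec-12-en-2-ol | C=CCCCCCCCCC[C@H](C)O | intermediate
6 | tert-butyl(diphenyl)[(2S)-tridec-12-en-2-yloxy]silane | C=CCCCCCCCCC[C@H](C)O[Si](c1ccccc1)(c1ccccc1)C(C)(C)C | intermediate
7 | secondary ozonide, 3-[(10S)-10-[(tert-butyldiphenylsilyl)oxy]undecyl]-1,2,4-trioxolane (epimers at C3) | C1OC(CCCCCCCCC[C@H](C)O[Si](c2ccccc2)(c2ccccc2)C(C)(C)C)OO1 | intermediate
8 | (11S)-11-[(tert-butyldiphenylsilyl)oxy]dodecanal | O=CCCCCCCCCC[C@H](C)O[Si](c1ccccc1)(c1ccccc1)C(C)(C)C | intermediate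
9 | methyl 3-oxohexanoate | CCCC(=O)CC(=O)OC | starting material
10 | methyl 2-ethyl-3-oxohexanoate (racemic) | CCCC(=O)C(CC)C(=O)OC | intermediate
11 | dilithium dienediolate (dilithium 2-ethyl-1-methoxyhexa-1,3-diene-1,3-diolate) | [Li+].[Li+].CCC=C([O-])C(CC)=C([O-])OC | intermediate
12 | methyl (15S)-15-[(tert-butyldiphenylsilyl)oxy]-2,4-diethyl-5-hydroxy-3-oxohexadecanoate (C2/C4/C5 mixture) | COC(=O)C(CC)C(=O)C(CC)C(O)CCCCCCCCC[C@H](C)O[Si](c1ccccc1)(c1ccccc1)C(C)(C)C | intermediate
13 | methyl (15S)-15-[(tert-butyldiphenylsilyl)oxy]-2,4-diethyl-3,5-dioxohexadecanoate (C2/C4 mixture) | COC(=O)C(CC)C(=O)C(CC)C(=O)CCCCCCCCC[C@H](C)O[Si](c1ccccc1)(c1ccccc1)C(C)(C)C | intermediate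
14 | 6-[(10S)-10-[(tert-butyldiphenylsilyl)oxy]undecyl]-3,5-diethyl-4-hydroxy-2H-pyran-2-one | CCc1c(O)c(CC)c(CCCCCCCCC[C@H](C)O[Si](c2ccccc2)(c2ccccc2)C(C)(C)C)oc1=O | intermediate
15 | 4-hydroxy-2-methoxypyrylium triflate, 6-[(10S)-10-[(tert-butyldiphenylsilyl)oxy]undecyl]-3,5-diethyl-4-hydroxy-2-methoxypyrylium trifluoromethanesulfonate | CCc1c(O)c(CC)c(CCCCCCCCC[C@H](C)O[Si](c2ccccc2)(c2ccccc2)C(C)(C)C)[o+]c1OC.[O-]S(=O)(=O)C(F)(F)F | intermediate
16 | 2-[(10S)-10-[(tert-butyldiphenylsilyl)oxy]undecyl]-3,5-diethyl-6-methoxy-4H-pyran-4-one | CCc1c(CCCCCCCCC[C@H](C)O[Si](c2ccccc2)(c2ccccc2)C(C)(C)C)oc(OC)c(CC)c1=O | intermediate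
17 | 3,5-diethyl-2-[(10S)-10-hydroxyundecyl]-6-methoxy-4H-pyran-4-one | CCc1c(CCCCCCCCC[C@H](C)O)oc(OC)c(CC)c1=O | intermediate
18 | (2S)-11-(3,5-diethyl-6-methoxy-4-oxo-4H-pyran-2-yl)undecan-2-yl acetate | CCc1c(CCCCCCCCC[C@H](C)OC(C)=O)oc(OC)c(CC)c1=O | target

## Step count and risks
Total step count: 11. Longest linear sequence: 10 (steps 1–4, then 6–11). Step 5 is the one-step side branch.

**Step 6 (dianion aldol).**
- Risks: incomplete second deprotonation of the doubly branched keto ester, enolisation of 8, and retro-aldol.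
- The fallback sets out from 10 and comes back at 12. It replaces the strongly basic dianion with a neutral silyl dienol ether in a Lewis-acid aldol.
- Compound 10 is silylated with TMSCl/Et3N to methyl 2-ethyl-3-[(trimethylsilyl)oxy]hex-2-enoate F1.
- This is deprotonated at C4 with LiN(iPr)2 at −78 °C and trapped with TMSCl to give the Chan-type diene 2-ethyl-1-methoxy-1,3-bis[(trimethylsilyl)oxy]hexa-1,3-diene F2.
- The diene adds through its terminal carbon to 8 under TiCl4 in CH2Cl2 at −78 °C (vinylogous Mukaiyama aldol). Aqueous work-up gives 12.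

**Step 7 (oxidation to the tricarbonyl).**
- Risks: 13 is prone to retro-Claisen cleavage and to loss on silica, and the aldol 12 can fragment.
- The fallback sets out from 8 and comes back at 13. It reaches the ketone oxidation level by a crossed Claisen-type acylation, so neither 12 nor an oxidant acting on it is needed.
- Compound 8 is oxidised under Pinnick conditions (NaClO2, NaH2PO4, 2-methylbut-2-ene, t-BuOH/H2O) to (11S)-11-[(tert-butyldiphenylsilyl)oxy]dodecanoic acid F3.
- The acid is coupled with MeNH(OMe)·HCl (EDC·HCl, Et3N, CH2Cl2) to (11S)-11-[(tert-butyldiphenylsilyl)oxy]-N-methoxy-N-methyldodecanamide F4.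
- The Weinreb amide is added to dianion 11 (2.5 equiv, made as in step 6) at −78 to 0 °C. The chelated tetrahedral adduct collapses only on quench and gives 13.

**Step 9 (regioselective methylation).**
- Risk: formation of the isomeric 4-methoxy-2-pyrone.
- The fallback sets out from 13 and comes back at 16. It skips 14 and 15, and the methoxy group of 16 is then the ester methoxy group that was never lost, so no regiochemical choice arises.
- Compound 13 is treated with PPh3/CCl4 in THF at reflux (Appel-type cyclodehydration).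
- The C5 enol is activated as its oxyphosphonium salt, the ester carbonyl oxygen closes the ring at C5, and loss of the C2 proton gives the 2-methoxy-4-pyrone directly.
- New compounds on this way: none F0.

## Further compounds
F1 | step 6 | methyl 2-ethyl-3-[(trimethylsilyl)oxy]hex-2-enoate | CCCC(O[Si](C)(C)C)=C(CC)C(=O)OC
F2 | step 6 | 2-ethyl-1-methoxy-1,3-bis[(trimethylsilyl)oxy]hexa-1,3-diene | CCC=C(O[Si](C)(C)C)C(CC)=C(OC)O[Si](C)(C)C
F3 | step 7 | (11S)-11-[(tert-butyldiphenylsilyl)oxy]dodecanoic acid | OC(=O)CCCCCCCCC[C@H](C)O[Si](c1ccccc1)(c1ccccc1)C(C)(C)C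
F4 | step 7 | (11S)-11-[(tert-butyldiphenylsilyl)oxy]-N-methoxy-N-methyldodecanamide | CON(C)C(=O)CCCCCCCCC[C@H](C)O[Si](c1ccccc1)(c1ccccc1)C(C)(C)C
F0 | step 9 | none | none
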